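## Structural features

The target is a 2,3-trans-dihydroflavonol. Benzene ring A is fused to the pyranone ring C (O1, C2, C3, C4, C4a, C8a); C2 carries the 4-hydroxyphenyl ring B, C3 a secondary hydroxyl and C4 the ketone. C2 and C3 are neighbouring stereocentres, both R, with H2 and H3 trans, so that aryl and hydroxyl can both be equatorial. Ring A has the phloroglucinol pattern: free hydroxyls on C5 (hydrogen-bonded to the C4 carbonyl) and C7, and between them on C6 a 1,1-dimethylallyl (2-methylbut-3-en-2-yl) group bound through its quaternary carbon. The fragile points are the ketol (base epimerises C3, opens ring C at O1–C2 or leads on to the flavonol), the doubly activated benzylic ether at C2, and the terminal alkene flanked by two phenols, which can add a phenol under strong acid or rearrange on heating. The real difficulty is threefold: to place the reverse prenyl group on C6 and not a normal prenyl group on C8, to tell apart the two oxygens ortho to the acyl carbon (one becomes O1, the other the C5 hydroxyl), and to set C2 absolutely and C3 relatively without ever treating the ketol with base. The key step uses the fact that C3–C4 can be carried as the double bond of a silyl enol ether: the C4 oxygen is that of the acetyl group on C4a, C3 is the inner carbon of a vinyl group on C2, and metathesis between the two closes ring C.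

## Logic of the disconnections

17 from 16: the two aryl O–CH2OCH3 bonds on O7 and O4' are cut last. These acetals are needed earlier to leave exactly the right hydroxyls free. The forward step must be mild enough to spare the ketol, the O1–C2 bond and the alkene.

16 from 14 (through 15): the C3–O bond is cut and C3=C4 is restored as the enol ether, with silyl groups back on O4 and O5. The base-sensitive ketol then exists only in the last two steps, and 14 has C2 as its only stereocentre. The forward oxidation must choose the enol ether over the vinyl group on the quaternary carbon, must attack the face opposite to the C2 aryl group, and must be unmasked without base.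

14 from 13: C3=C4 is cut by retro-metathesis into the silyl enol ether on C4a and the vinyl group on C2. Ring C is opened and the problem becomes an acyclic aryl allyl ether of an acetophenone. The descriptor S at C2 in 13 and 14 and R in 15–17 describe the same spatial arrangement; only the rank of C3 against the aryl group changes once C3 bears oxygen, so the structures of 13 and 14 need no correction. The forward step must join a hindered 1,1-disubstituted enol ether to a monosubstituted alkene in the presence of a third terminal alkene and must not isomerise the allylic ether.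

13 from 12: the O4–Si and O5–Si bonds are cut. Both silyl groups go on in one operation directly before metathesis, so the enol ether is never carried through other chemistry. The forward step must silylate a phenol lying between an acyl group and a quaternary carbon without ionising the allylic ether.

12 from 7 and 11: O1–C2 is cut. This bond carries the only stereocentre of 12, and a catalytic asymmetric allylic etherification makes it from an achiral linear allyl donor and a phenol. The forward step must give the branched isomer, control the configuration, and choose between the two ortho hydroxyls of 7; the quaternary carbon next to one of them is relied on for that choice.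

11 from 10, 9 and 8: the carbonate C–O bond, the two new C–H bonds at the carbinol carbon and the O4'–CH2 bond are cut in turn. This leads to a commercial cinnamate ester in three routine operations with the E geometry already in place.

7 from 6: the O7–CH2 bond is cut. The forward step must alkylate the para hydroxyl only.

6 from 3 (through 4 and 5): the bond from C6 to the quaternary carbon is cut by a retro-[3,3] shift to an allyl ether on the oxygen para to the acetyl carbon. This placement corrects the one weak point of an approach through an ether on an ortho oxygen. An ortho ether leaves the para carbon free, and the first-formed dienone is known to go on by Cope shift to a normal prenyl group on that carbon (the later C8). With the ether on the para oxygen both ortho carbons are equivalent by symmetry and the para carbon is blocked by the acetyl group, so only the 1,1-dimethylallyl isomer can form. The forward step must keep the new phenol from reacting with the alkene at high temperature.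

3 from 1 and 2: the O–CH2 bond of the allyl ether is cut, which leads to the two commercial starting materials. The forward step must alkylate only the para oxygen of a triol.

## Other disconnections considered

Alternative 1: The cut is C4–C4a. In the forward direction (2R,3R)-3-[3,5-bis(allyloxy)-4-(2-methylbut-3-en-2-yl)phenoxy]-3-[4-(allyloxy)phenyl]-2-hydroxypropanoic acid A1 would be activated with trifluoroacetic anhydride and would acylate its own aryloxy ring ortho to the ether oxygen to give the tris(allyloxy) flavanonol A2. Removal of the allyl groups with Pd(PPh3)4 and a soft nucleophile would give 17.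
- In favour: the aryloxy ring of A1 is symmetric about the axis through the ether oxygen and the quaternary carbon, so both ortho carbons are the same and no choice between two ortho oxygens is needed. On this point the alternative is better than the chosen plan, which relies on hindrance in step 7.
- In favour: both stereocentres are in place before ring closure and could come from reagent-controlled dihydroxylation chemistry, so C3 would not depend on a substrate-controlled oxidation (equal or better). The neutral deallylation at the end is milder than the acid of step 11 (better).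
- Against: the benzylic aryl ether of A1 would have to be made with defined configuration from a hindered, electron-rich phenol at a 4-alkoxybenzylic carbon, where ionisation competes.
- Against: in the acylating medium the same C–O bond can ionise, or the activated acid can lose aryloxide by β-elimination before the ring closes.
- Against: the hydroxyl of A1 is acylated as well, and the alkene and three allyl ethers sit in strong acid on a very electron-rich ring.
- Comparison: on structure the alternative removes the ortho-oxygen problem but needs the same Claisen chemistry for the dimethylallyl group. On mechanism it is an electrophilic substitution in strong acid against a neutral metathesis, and the chosen plan keeps the C2 ether away from acid until the last step. On step economy the two are about equal.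

Alternative 2: The cut is O1–C2 and C3–C4. A chiral confined Brønsted acid would dehydrate 3-(allyloxy)-2-(hydroxymethyl)-5-(methoxymethoxy)-4-(2-methylbut-3-en-2-yl)phenol A3 to the ortho-quinone methide A4, which would add (E)-2-[4-(methoxymethoxy)phenyl]ethenyl benzoate A5 in a [4+2] reaction to give the flavan-3-yl benzoate A6.
- In favour: two bonds, ring C and both stereocentres would be made in one catalytic step. This is more convergent than the chosen key step, which forms one bond and no stereocentre (better on this point). The trans relation would follow from the E geometry of A5 in a suprafacial addition.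
- Against: A6 is a flavan. C4 is a methylene and would have to be oxidised to the ketone late, beside the doubly activated C2–H, the terminal alkene and electron-rich rings. This is the main weakness.
- Against: A4 carries three oxygen donors and is a weak electrophile, and enol esters are weak 2π partners, so reactivity and enantiocontrol are the least secure of the four plans.
- Against: A3 needs the same discrimination of ring A oxygens as 7, so nothing is saved before the key step. Three kinds of protecting group would have to be removed, the benzoate by base once the ketol exists.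
- Comparison: on structure the effort for ring A is equal and the oxidation level at C4 is wrong. On mechanism one asymmetric cycloaddition would set both centres (an advantage) but with thinner precedent than iridium catalysis for C2 and substrate control for C3. On step economy the way to the ring is shorter and the way after it longer, so the total is not shorter.

Alternative 3: The cut is O1–C8a and C4–C4a. CsF would release the aryne A8 from 3,5-bis(methoxymethoxy)-4-(2-methylbut-3-en-2-yl)-2-(trimethylsilyl)phenyl trifluoromethanesulfonate A7. The alkoxide of methyl (2R,3R)-3-hydroxy-2-(methoxymethoxy)-3-[4-(methoxymethoxy)phenyl]propanoate A9 would add at C8a, and the aryl anion at C4a would close on the ester to give the tetrakis(methoxymethoxy) flavanone A10.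
- In favour: ring A would be inserted in one step with C4 already a ketone. Both stereocentres come with A9 from reagent-controlled chemistry (equal or better for C3).
- In favour: the alkoxy group next to the aryne bond directs the nucleophile to the distal carbon and stabilises the anion beside it, which is the orientation needed. The regiochemistry of this step is as secure as in the chosen plan. Only one kind of protecting group is used.
- Against: A7 is a hexasubstituted benzene whose ortho silyl and triflate groups must be built on the phloroglucinol core after the dimethylallyl group. This clearly takes more steps than 7.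
- Against: under fluoride the alkoxide of A9 can fragment by retro-aldol cleavage and lose both stereocentres, and it is a weaker aryne trap than the phenoxides for which such annulations are established. The aryl anion can be protonated before it acylates.
- Against: A10 has an acidic C3–H and a β-aryloxy ketone in a basic medium. Four MOM groups, one of them on a secondary alcohol, need stronger acid at the end than the two aryl MOM groups of 16.
- Comparison: on structure this is the most convergent plan but has the longest ring A synthesis. On mechanism it is anionic and basic, whereas the chosen plan never exposes the C3-oxygenated ketone to base. On step economy it is probably longer overall.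

Key step: step 9

Assumption: the (Sa,Sc,Sc) phosphoramidite is taken to direct oxygen nucleophiles to the face of the allyl intermediate that gives the S ether; if the sense of induction were the opposite, the (Ra,Rc,Rc) ligand would be used with no other change.

## Route

Step 1
Reactants: 1 2,4,6-trihydroxyacetophenone; 2 prenyl bromide (1-bromo-3-methylbut-2-ene)
Product: 3 1-[2,6-dihydroxy-4-(3-methylbut-2-enyloxy)phenyl]ethanone
Conditions: K2CO3 (1.1 equiv), 2 (1.0 equiv), acetone, rt
Reagents that add atoms: none
Why: Williamson ether synthesis; the para hydroxyl is the most acidic and is not hydrogen-bonded to the acetyl group, so one equivalent of base and of the primary allylic bromide should alkylate there, and room temperature holds back a second O-alkylation and C-alkylation.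

Step 2
Reactants: 3 1-[2,6-dihydroxy-4-(3-methylbut-2-enyloxy)phenyl]ethanone
Product: 6 1-[2,4,6-trihydroxy-3-(2-methylbut-3-en-2-yl)phenyl]ethanone, via bis-TMS ether 4 (not isolated), via tris-TMS ether 5 (not isolated)
Conditions: N,O-bis(trimethylsilyl)acetamide (5 equiv), N,N-diethylaniline, 185 °C, sealed tube; then citric acid, MeOH–H2O, rt
Reagents that add atoms: none
Why: Aromatic Claisen rearrangement; the [3,3] shift from the para oxygen to either of the two equivalent ortho carbons gives the 1,1-dimethylallyl group after enolisation, the acetyl-bearing para carbon allows no productive Cope shift, and silylation of every phenol in the flask should suppress addition of the new phenol to the alkene and the abnormal Claisen pathway before mild acidic methanolysis frees the triol.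

Step 3
Reactants: 6 1-[2,4,6-trihydroxy-3-(2-methylbut-3-en-2-yl)phenyl]ethanone
Product: 7 1-[2,6-dihydroxy-4-(methoxymethoxy)-3-(2-methylbut-3-en-2-yl)phenyl]ethanone
Conditions: MOMCl (1.05 equiv), i-Pr2NEt (1.5 equiv), CH2Cl2, −20 to 0 °C
Reagents that add atoms: chloromethyl methyl ether, COCCl
Why: Amine-mediated O-alkylation to the MOM ether; the para hydroxyl is again the most acidic and is not engaged with the carbonyl, so one equivalent of the small electrophile should react there despite the neighbouring quaternary carbon and leave both ortho hydroxyls free.

Step 4
Reactants: 8 methyl (E)-3-(4-hydroxyphenyl)prop-2-enoate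
Product: 9 methyl (E)-3-[4-(methoxymethoxy)phenyl]prop-2-enoate
Conditions: MOMCl (1.3 equiv), i-Pr2NEt, CH2Cl2, 0 °C to rt
Reagents that add atoms: chloromethyl methyl ether, COCCl
Why: MOM protection of a phenol under amine base; the conjugated ester is inert.

Step 5
Reactants: 9 methyl (E)-3-[4-(methoxymethoxy)phenyl]prop-2-enoate
Product: 10 (E)-3-[4-(methoxymethoxy)phenyl]prop-2-en-1-ol
Conditions: i-Bu2AlH (2.2 equiv), CH2Cl2, −78 °C; aqueous potassium sodium tartrate
Reagents that add atoms: none
Why: 1,2-Reduction of the conjugated ester to the allylic alcohol by the aluminium hydride at low temperature, which leaves the E alkene and the aryl acetal untouched.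

Step 6
Reactants: 10 (E)-3-[4-(methoxymethoxy)phenyl]prop-2-en-1-ol
Product: 11 methyl (E)-3-[4-(methoxymethoxy)phenyl]prop-2-enyl carbonate
Conditions: ClCO2Me (1.3 equiv), pyridine, CH2Cl2, 0 °C
Reagents that add atoms: methyl chloroformate, COC(=O)Cl
Why: Acylation of the primary allylic alcohol with a chloroformate gives the linear carbonate used as allyl donor.

Step 7
Reactants: 7 1-[2,6-dihydroxy-4-(methoxymethoxy)-3-(2-methylbut-3-en-2-yl)phenyl]ethanone; 11 methyl (E)-3-[4-(methoxymethoxy)phenyl]prop-2-enyl carbonate
Product: 12 1-[2-hydroxy-4-(methoxymethoxy)-6-{(1S)-1-[4-(methoxymethoxy)phenyl]prop-2-enyloxy}-3-(2-methylbut-3-en-2-yl)phenyl]ethanone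
Conditions: [Ir(cod)Cl]2 (2 mol %), (Sa,Sc,Sc)-O,O'-(1,1'-binaphthyl-2,2'-diyl) N,N-bis(1-phenylethyl)phosphoramidite (4 mol %), n-PrNH2 (activation at 50 °C, then evaporated); 7, NaH (1.0 equiv), THF, 0 °C; then 11 (1.1 equiv), THF, rt
Reagents that add atoms: none
Why: Iridium-catalysed asymmetric allylic etherification; the catalyst formed from [Ir(cod)Cl]2 and the phosphoramidite ionises the linear carbonate, aryloxides attack the allyl intermediate at its aryl-substituted end to give the branched ether, and the ligand sets the new C2 stereocentre as S; of the two hydroxyls of 7 only the one flanked by hydrogen should react, because the other is shielded by the quaternary carbon and, with one equivalent of base, stays protonated and hydrogen-bonded.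

Step 8
Reactants: 12 1-[2-hydroxy-4-(methoxymethoxy)-6-{(1S)-1-[4-(methoxymethoxy)phenyl]prop-2-enyloxy}-3-(2-methylbut-3-en-2-yl)phenyl]ethanone
Product: 13 tert-butyl[(1-{2-(tert-butyldimethylsilyloxy)-4-(methoxymethoxy)-6-{(1S)-1-[4-(methoxymethoxy)phenyl]prop-2-enyloxy}-3-(2-methylbut-3-en-2-yl)phenyl}ethenyl)oxy]dimethylsilane
Conditions: TBSOTf (3 equiv), Et3N (5 equiv), CH2Cl2, −78 to 0 °C
Reagents that add atoms: tert-butyldimethylsilyl trifluoromethanesulfonate, CC(C)(C)[Si](C)(C)OS(=O)(=O)C(F)(F)F
Why: Silyl triflate with amine base silylates the remaining hindered phenol and converts the aryl methyl ketone into its silyl enol ether by soft enolisation (only the methyl group can enolise); low temperature and excess amine should keep the acid-labile allylic ether and the MOM groups intact.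

Step 9
Reactants: 13 tert-butyl[(1-{2-(tert-butyldimethylsilyloxy)-4-(methoxymethoxy)-6-{(1S)-1-[4-(methoxymethoxy)phenyl]prop-2-enyloxy}-3-(2-methylbut-3-en-2-yl)phenyl}ethenyl)oxy]dimethylsilane
Product: 14 (2S)-4,5-bis(tert-butyldimethylsilyloxy)-7-(methoxymethoxy)-2-[4-(methoxymethoxy)phenyl]-6-(2-methylbut-3-en-2-yl)-2H-chromene
Conditions: second-generation Grubbs catalyst RuCl2(=CHPh)(PCy3)(H2IMes) (10 mol %), 1,4-benzoquinone (20 mol %), toluene (0.005 M), 70 °C, argon purge
Reagents that add atoms: none
Why: Ring-closing olefin metathesis by the metallacyclobutane mechanism: the catalyst exchanges its benzylidene with the monosubstituted vinyl group on C2, the resulting ruthenium alkylidene undergoes [2+2] cycloaddition with the 1,1-disubstituted silyl enol ether, and cycloreversion releases the C3=C4 enol ether and a ruthenium methylidene, with ethylene leaving the solution. The closest known reactions are the ring-closing metathesis of acyclic silyl enol ethers to cyclic silyl enol ethers and of allyl 2-vinylphenyl ethers to 2H-chromenes. Ring C is closed as a six-membered ring with the new double bond inside the ring, the inner carbon of each alkene becoming a ring atom (C3 and C4). No stereocentre is formed and C2 takes no part in the mechanism; benzoquinone is added to intercept ruthenium hydrides that could move the allylic double bond toward C2. The step needs chemoselectivity among three terminal alkenes: the vinyl group of the 1,1-dimethylallyl unit sits on a quaternary carbon, is engaged very slowly, and could reach the other alkenes only through a meta- or para-bridged ring, so it should stay out. High dilution disfavours intermolecular metathesis through the C2 vinyl group. The enol ether is hindered and twisted out of the plane of ring A, which is why heating and a full catalyst loading are planned.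

Step 10
Reactants: 14 (2S)-4,5-bis(tert-butyldimethylsilyloxy)-7-(methoxymethoxy)-2-[4-(methoxymethoxy)phenyl]-6-(2-methylbut-3-en-2-yl)-2H-chromene
Product: 16 (2R,3R)-3,5-dihydroxy-7-(methoxymethoxy)-2-[4-(methoxymethoxy)phenyl]-6-(2-methylbut-3-en-2-yl)chroman-4-one, via silyloxy epoxide 15 (not isolated)
Conditions: dimethyldioxirane (1.1 equiv, acetone), CH2Cl2, −78 to −30 °C; then Bu4NF, AcOH (1:1, 3 equiv), THF, 0 °C
Reagents that add atoms: dimethyldioxirane, CC1(C)OO1
Why: Rubottom oxidation; the electrophilic dioxirane should epoxidise the electron-rich trisubstituted enol ether far faster than the hindered monosubstituted alkene and from the face of C3=C4 opposite to the C2 aryl group, which sets C3 as R with the oxygen trans to the aryl group; buffered fluoride then removes the silyl group from the C4 oxygen so that the epoxide collapses to the ketol with the C3–O bond retained, and cleaves the C5 silyl ether in the same operation without base.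

Step 11
Reactants: 16 (2R,3R)-3,5-dihydroxy-7-(methoxymethoxy)-2-[4-(methoxymethoxy)phenyl]-6-(2-methylbut-3-en-2-yl)chroman-4-one
Product: 17 (2R,3R)-3,5,7-trihydroxy-2-(4-hydroxyphenyl)-6-(2-methylbut-3-en-2-yl)chroman-4-one
Conditions: HCl (1 M in MeOH), THF, rt to 40 °C
Reagents that add atoms: none
Why: Acid-catalysed acetal exchange with methanol removes the two aryl MOM groups; dilute acid at moderate temperature should leave the ketol, the O1–C2 ether and the monosubstituted alkene (which could give only a secondary cation) unchanged, so C2 and C3 keep their configuration.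

## Compound list

1 | 2,4,6-trihydroxyacetophenone | CC(=O)c1c(O)cc(O)cc1O | starting material
2 | prenyl bromide (1-bromo-3-methylbut-2-ene) | CC(C)=CCBr | starting material
3 | 1-[2,6-dihydroxy-4-(3-methylbut-2-enyloxy)phenyl]ethanone | CC(=O)c1c(O)cc(OCC=C(C)C)cc1O | intermediate
4 | 1-[4-(3-methylbut-2-enyloxy)-2,6-bis(trimethylsilyloxy)phenyl]ethanone | CC(=O)c1c(O[Si](C)(C)C)cc(OCC=C(C)C)cc1O[Si](C)(C)C | intermediate
5 | 1-[3-(2-methylbut-3-en-2-yl)-2,4,6-tris(trimethylsilyloxy)phenyl]ethanone | CC(=O)c1c(O[Si](C)(C)C)cc(O[Si](C)(C)C)c(C(C)(C)C=C)c1O[Si](C)(C)C | intermediate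
6 | 1-[2,4,6-trihydroxy-3-(2-methylbut-3-en-2-yl)phenyl]ethanone | CC(=O)c1c(O)cc(O)c(C(C)(C)C=C)c1O | intermediate
7 | 1-[2,6-dihydroxy-4-(methoxymethoxy)-3-(2-methylbut-3-en-2-yl)phenyl]ethanone | CC(=O)c1c(O)cc(OCOC)c(C(C)(C)C=C)c1O | intermediate
8 | methyl (E)-3-(4-hydroxyphenyl)prop-2-enoate | COC(=O)/C=C/c1ccc(O)cc1 | starting material
9 | methyl (E)-3-[4-(methoxymethoxy)phenyl]prop-2-enoate | COC(=O)/C=C/c1ccc(OCOC)cc1 | intermediate
10 | (E)-3-[4-(methoxymethoxy)phenyl]prop-2-en-1-ol | OC/C=C/c1ccc(OCOC)cc1 | intermediate
11 | methyl (E)-3-[4-(methoxymethoxy)phenyl]prop-2-enyl carbonate | COC(=O)OC/C=C/c1ccc(OCOC)cc1 | intermediate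
12 | 1-[2-hydroxy-4-(methoxymethoxy)-6-{(1S)-1-[4-(methoxymethoxy)phenyl]prop-2-enyloxy}-3-(2-methylbut-3-en-2-yl)phenyl]ethanone | C=C[C@@H](c1ccc(OCOC)cc1)Oc1cc(OCOC)c(C(C)(C)C=C)c(O)c1C(C)=O | intermediate
13 | tert-butyl[(1-{2-(tert-butyldimethylsilyloxy)-4-(methoxymethoxy)-6-{(1S)-1-[4-(methoxymethoxy)phenyl]prop-2-enyloxy}-3-(2-methylbut-3-en-2-yl)phenyl}ethenyl)oxy]dimethylsilane | C=C[C@@H](c1ccc(OCOC)cc1)Oc1cc(OCOC)c(C(C)(C)C=C)c(O[Si](C)(C)C(C)(C)C)c1C(=C)O[Si](C)(C)C(C)(C)C | intermediate
14 | (2S)-4,5-bis(tert-butyldimethylsilyloxy)-7-(methoxymethoxy)-2-[4-(methoxymethoxy)phenyl]-6-(2-methylbut-3-en-2-yl)-2H-chromene | C=CC(C)(C)c1c(OCOC)cc2c(c1O[Si](C)(C)C(C)(C)C)C(O[Si](C)(C)C(C)(C)C)=C[C@@H](c1ccc(OCOC)cc1)O2 | intermediate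
15 | (2R,3R,4R)-4,5-bis(tert-butyldimethylsilyloxy)-3,4-epoxy-7-(methoxymethoxy)-2-[4-(methoxymethoxy)phenyl]-6-(2-methylbut-3-en-2-yl)chromane (epoxide oxygen anti to the C2 aryl group) | C=CC(C)(C)c1c(OCOC)cc2c(c1O[Si](C)(C)C(C)(C)C)[C@]3(O[Si](C)(C)C(C)(C)C)O[C@@H]3[C@@H](c1ccc(OCOC)cc1)O2 | intermediate
16 | (2R,3R)-3,5-dihydroxy-7-(methoxymethoxy)-2-[4-(methoxymethoxy)phenyl]-6-(2-methylbut-3-en-2-yl)chroman-4-one | C=CC(C)(C)c1c(OCOC)cc2c(c1O)C(=O)[C@H](O)[C@@H](c1ccc(OCOC)cc1)O2 | intermediate
17 | (2R,3R)-3,5,7-trihydroxy-2-(4-hydroxyphenyl)-6-(2-methylbut-3-en-2-yl)chroman-4-one (CNP0527000.1) | C=CC(C)(C)c1c(O)cc2c(c1O)C(=O)[C@H](O)[C@@H](c1ccc(O)cc1)O2 | target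

## Step count and least certain steps

Total step count: 11. Longest linear sequence: 8 steps (steps 1, 2, 3, 7, 8, 9, 10, 11 from 1; the branch from 8 through steps 4–6 joins at step 7 and is equally long).

Step 9 (key step). The catalyst may fail to engage the hindered, twisted enol ether, so that the alkylidene formed at the C2 vinyl group is diverted into intermolecular metathesis or decays to hydride species that isomerise the allylic ether; crowding between the two silyloxy groups at the peri positions builds up as the ring closes. The fallback sets out from 12 and returns at 16, and changes the architecture of the substrate, not the catalyst: the enol oxygen and the C5 oxygen are tied into one ring before metathesis. 12 with t-Bu2Si(OTf)2 and Et3N (CH2Cl2, 0 °C) should give the cyclic silylene enol ether (S)-2,2-di-tert-butyl-7-(methoxymethoxy)-5-{1-[4-(methoxymethoxy)phenyl]prop-2-enyloxy}-8-(2-methylbut-3-en-2-yl)-4-methylidene-4H-1,3,2-benzodioxasiline F1. Its dioxasiline ring holds the enol ether in the plane of ring A with the CH2 turned toward the C2 vinyl group and leaves no second bulky silyl group at the peri position; it also replaces the intermolecular silylation of the hindered phenol in step 8 by a ring closure. Metathesis with the same catalyst would give (2S)-4,5-(di-tert-butylsilanediyldioxy)-7-(methoxymethoxy)-2-[4-(methoxymethoxy)phenyl]-6-(2-methylbut-3-en-2-yl)-2H-chromene F2, dimethyldioxirane its 3,4-epoxide anti to the aryl group F3 (not isolated), and Bu4NF with AcOH would release 16.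

Step 7. Capture of the allyl intermediate by a weakly nucleophilic, hydrogen-bonded acyl aryloxide may be slow; the product ether has a good leaving group and can be ionised again by the catalyst, with loss of enantiomeric purity and drift to the linear ether; C-allylation of ring A and attack through the hindered oxygen are further risks. The fallback sets out from 11 and 7 and returns at 12: C2 is set on a small oxygen nucleophile and the aryl ether is then made with inversion. 11 with KOSiEt3 under the same catalyst system carrying the (Ra,Rc,Rc) ligand should give (R)-triethyl{1-[4-(methoxymethoxy)phenyl]prop-2-enyloxy}silane F4; Bu4NF gives (R)-1-[4-(methoxymethoxy)phenyl]prop-2-en-1-ol F5; Mitsunobu reaction of F5 with 7 (PPh3, diisopropyl azodicarboxylate, toluene, −20 °C) should etherify the unhindered hydroxyl with inversion and give 12.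

Step 2. At the temperature of the rearrangement, incomplete silyl capture would allow addition of the new phenol to the neighbouring alkene or the abnormal Claisen shift of the side chain, and the silylating agent may decompose. The fallback sets out from 3 and returns at 6, with acyl instead of silyl capture and isolated esters. 3 is acetylated (Ac2O, pyridine, rt) to 1-[2,6-diacetoxy-4-(3-methylbut-2-enyloxy)phenyl]ethanone F6; F6 is heated with Ac2O in N,N-diethylaniline (185 °C), the classical way of trapping the phenol of an ortho-(1,1-dimethylallyl) Claisen product as its ester, to give 1-[2,4,6-triacetoxy-3-(2-methylbut-3-en-2-yl)phenyl]ethanone F7; methanolysis (K2CO3, degassed MeOH, 0 °C) returns 6.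

Step 3. Site selectivity may be poor: the quaternary carbon next to the para hydroxyl may slow its alkylation enough for the unhindered ortho hydroxyl to compete, and a second alkylation may follow. The fallback sets out from 6 and returns at 7: protect exhaustively, then deprotect selectively. 6 with MOMCl (2.5 equiv) and i-Pr2NEt should give 1-[2-hydroxy-4,6-bis(methoxymethoxy)-3-(2-methylbut-3-en-2-yl)phenyl]ethanone F8, the hydroxyl between the acetyl group and the quaternary carbon being the least reactive; the MOM group ortho to the acyl group, the more labile of the two because of the neighbouring carbonyl, is then removed with dilute HCl in MeOH at rt to give 7.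

## Further compounds

F1 | step 9 | (S)-2,2-di-tert-butyl-7-(methoxymethoxy)-5-{1-[4-(methoxymethoxy)phenyl]prop-2-enyloxy}-8-(2-methylbut-3-en-2-yl)-4-methylidene-4H-1,3,2-benzodioxasiline | C=C[C@@H](c1ccc(OCOC)cc1)Oc1cc(OCOC)c(C(C)(C)C=C)c2O[Si](C(C)(C)C)(C(C)(C)C)OC(=C)c12
F2 | step 9 | (2S)-4,5-(di-tert-butylsilanediyldioxy)-7-(methoxymethoxy)-2-[4-(methoxymethoxy)phenyl]-6-(2-methylbut-3-en-2-yl)-2H-chromene | C=CC(C)(C)c1c(OCOC)cc2c3c1O[Si](C(C)(C)C)(C(C)(C)C)OC3=C[C@@H](c1ccc(OCOC)cc1)O2
F3 | step 9 | (2R,3R,4R)-3,4-epoxide of F2, epoxide oxygen anti to the C2 aryl group | C=CC(C)(C)c1c(OCOC)cc2c3c1O[Si](C(C)(C)C)(C(C)(C)C)O[C@]34O[C@@H]4[C@@H](c1ccc(OCOC)cc1)O2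
F4 | step 7 | (R)-triethyl{1-[4-(methoxymethoxy)phenyl]prop-2-enyloxy}silane | C=C[C@H](c1ccc(OCOC)cc1)O[Si](CC)(CC)CC
F5 | step 7 | (R)-1-[4-(methoxymethoxy)phenyl]prop-2-en-1-ol | C=C[C@H](c1ccc(OCOC)cc1)O
F6 | step 2 | 1-[2,6-diacetoxy-4-(3-methylbut-2-enyloxy)phenyl]ethanone | CC(=O)Oc1cc(OCC=C(C)C)cc(OC(C)=O)c1C(C)=O
F7 | step 2 | 1-[2,4,6-triacetoxy-3-(2-methylbut-3-en-2-yl)phenyl]ethanone | CC(=O)Oc1cc(OC(C)=O)c(C(C)(C)C=C)c(OC(C)=O)c1C(C)=O
F8 | step 3 | 1-[2-hydroxy-4,6-bis(methoxymethoxy)-3-(2-methylbut-3-en-2-yl)phenyl]ethanone | CC(=O)c1c(OCOC)cc(OCOC)c(C(C)(C)C=C)c1O
A1 | alternative 1 | (2R,3R)-3-[3,5-bis(allyloxy)-4-(2-methylbut-3-en-2-yl)phenoxy]-3-[4-(allyloxy)phenyl]-2-hydroxypropanoic acid | OC(=O)[C@H](O)[C@@H](c1ccc(OCC=C)cc1)Oc1cc(OCC=C)c(C(C)(C)C=C)c(OCC=C)c1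
A2 | alternative 1 | (2R,3R)-5,7-bis(allyloxy)-2-[4-(allyloxy)phenyl]-3-hydroxy-6-(2-methylbut-3-en-2-yl)chroman-4-one | C=CC(C)(C)c1c(OCC=C)cc2c(c1OCC=C)C(=O)[C@H](O)[C@@H](c1ccc(OCC=C)cc1)O2
A3 | alternative 2 | 3-(allyloxy)-2-(hydroxymethyl)-5-(methoxymethoxy)-4-(2-methylbut-3-en-2-yl)phenol | OCc1c(O)cc(OCOC)c(C(C)(C)C=C)c1OCC=C
A4 | alternative 2 | 5-(allyloxy)-3-(methoxymethoxy)-4-(2-methylbut-3-en-2-yl)-6-methylidenecyclohexa-2,4-dien-1-one | C=C1C(=O)C=C(OCOC)C(C(C)(C)C=C)=C1OCC=C
A5 | alternative 2 | (E)-2-[4-(methoxymethoxy)phenyl]ethenyl benzoate | O=C(O/C=C/c1ccc(OCOC)cc1)c1ccccc1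
A6 | alternative 2 | (2R,3S)-5-(allyloxy)-7-(methoxymethoxy)-2-[4-(methoxymethoxy)phenyl]-6-(2-methylbut-3-en-2-yl)chroman-3-yl benzoate | C=CC(C)(C)c1c(OCOC)cc2c(c1OCC=C)C[C@H](OC(=O)c1ccccc1)[C@@H](c1ccc(OCOC)cc1)O2
A7 | alternative 3 | 3,5-bis(methoxymethoxy)-4-(2-methylbut-3-en-2-yl)-2-(trimethylsilyl)phenyl trifluoromethanesulfonate | C=CC(C)(C)c1c(OCOC)cc(OS(=O)(=O)C(F)(F)F)c([Si](C)(C)C)c1OCOC
A8 | alternative 3 | 3,5-bis(methoxymethoxy)-4-(2-methylbut-3-en-2-yl)-1,2-didehydrobenzene | C=CC(C)(C)C1=C(OCOC)C#CC=C1OCOC
A9 | alternative 3 | methyl (2R,3R)-3-hydroxy-2-(methoxymethoxy)-3-[4-(methoxymethoxy)phenyl]propanoate | COC(=O)[C@H](OCOC)[C@H](O)c1ccc(OCOC)cc1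
A10 | alternative 3 | (2R,3R)-3,5,7-tris(methoxymethoxy)-2-[4-(methoxymethoxy)phenyl]-6-(2-methylbut-3-en-2-yl)chroman-4-one | C=CC(C)(C)c1c(OCOC)cc2c(c1OCOC)C(=O)[C@H](OCOC)[C@@H](c1ccc(OCOC)cc1)O2
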